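**Plan**

1. Numbering (target): C1 and C10 are the oxirane carbons, C14 is the CH2OH on C10, C4=C5 is the Z-alkene (methyl C15), C6 the lactone carbinol, C7 the ring-fusion carbon, C8 the ester carbinol, C9 the ring CH2, C11–C13 the methylene-lactone carbons. Enabling feature: the fully substituted oxirane carbon C10 lies one methylene (C9) from the oxygen-bearing C8, so the ten-membered ring holds a latent aldol (C8=O/C9/C10–O) whose carbinol oxygen is also the oxirane oxygen on C1; carbocycle and oxirane can therefore be made in one event.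
2. Retrosynthetic cuts, in order: the C14–O benzyl ether; the lactone C12=O/C6–O (from a C6,C12-diol); the C8 ester and C8–H (from the ring ketone); C9–C10 together with C1–O (C8 methyl-ketone enolate onto a C10 ketone carrying chloride at C1); then in the chain C8–C9 (methyl onto a Weinreb amide), C6–C7 (syn aldol), C10–C14 (alkoxymethyllithium onto an aldehyde) and C1–Cl.
3. Forward: nerol supplies C1–C6 with the Z-alkene; homologation by C10, α-chlorination at C1 and addition of C14 build the chlorohydrin end; the aldol at C6 joins the C7/C8/C11–C13 piece; the methyl ketone becomes a silyl enol ether and C10 is oxidised last; one cascade closes the ten-membered ring and then the oxirane; the lactone ring is closed near the end.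
4. Stereochemistry: C1 from catalyst-controlled α-chlorination (S chloride, inverted once on oxirane closure); C6 and C7 from the (S)-4-benzyloxazolidinone boron aldol; C10 from the C1 chloride during the cascade (Cornforth sense); C8 from peripheral hydride delivery to the ring ketone; 4Z from nerol.

Key step: step 22

Remark: (2R,5R)-2,5-diphenylpyrrolidine is assumed to deliver the 2S α-chloro aldehyde; if the sense is the opposite, its enantiomer is used.
Remark: compounds 12–15 and 25–31 are carried as both C10 epimers, because C10 becomes a ketone in step 21.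

**Route**

Step 1
Reactants: 1 nerol
Product: 2 neryl tert-butyldiphenylsilyl ether
Conditions: t-BuPh2SiCl, imidazole, CH2Cl2, 0 °C → rt
Reagents that add atoms: tert-butyl(chloro)diphenylsilane, CC(C)(C)[Si](Cl)(c1ccccc1)c1ccccc1
Why: Silylation of the primary allylic alcohol with a silyl chloride and imidazole should be clean, and the bulky acid-stable group is chosen to survive the acidic hydrolysis of step 5; no stereocentre is formed.

Step 2
Reactants: 2 neryl tert-butyldiphenylsilyl ether
Product: 3 terminal epoxide of 2 (racemic)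
Conditions: 3-chloroperbenzoic acid (1.05 equiv), NaHCO3, CH2Cl2, −20 → 0 °C
Reagents that add atoms: 3-chloroperbenzoic acid, OOC(=O)c1cccc(Cl)c1
Why: Prilezhaev epoxidation should take the terminal isopropylidene alkene, the more electron-rich and less hindered of the two trisubstituted alkenes (C4=C5 is deactivated by the allylic oxygen and screened by the silyl group); the epoxide configuration is irrelevant because it is cleaved in step 3.

Step 3
Reactants: 3 terminal epoxide
Product: 4 (4Z)-6-[(tert-butyldiphenylsilyl)oxy]-4-methylhex-4-enal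
Conditions: H5IO6, THF/H2O, 0 °C
Reagents that add atoms: none
Why: Periodic acid opens the epoxide to the glycol and cleaves it (glycol cleavage), releasing acetone and the aldehyde whose carbonyl carbon is C1; the silyl ether and the Z-alkene are inert.

Step 4
Reactants: 4 C1 aldehyde
Product: 5 methyl enol ether (E/Z mixture at the new double bond)
Conditions: Ph3P(CH2OMe)Cl, NaN(SiMe3)2, THF, 0 °C; then 4, −78 → 0 °C
Reagents that add atoms: (methoxymethyl)triphenylphosphonium chloride, COC[P+](c1ccccc1)(c1ccccc1)c1ccccc1.[Cl-]
Why: Wittig methoxymethylenation adds C10 as an enol ether carbon without touching the silyl ether or the trisubstituted alkene; the geometry of the enol ether is irrelevant.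

Step 5
Reactants: 5 methyl enol ether
Product: 6 (5Z)-7-[(tert-butyldiphenylsilyl)oxy]-5-methylhept-5-enal
Conditions: HCl (1 M aq.), THF, rt
Reagents that add atoms: water, O
Why: Acid hydrolysis of the enol ether gives the homologated aldehyde (C10 is now the carbonyl carbon, C1 its α-methylene); the tert-butyldiphenylsilyl ether resists dilute acid and the remote Z-alkene is not conjugated, so it cannot isomerise.

Step 6
Reactants: 6 C10 aldehyde
Product: 7 (2S,5Z)-7-[(tert-butyldiphenylsilyl)oxy]-2-chloro-5-methylhept-5-enal
Conditions: N-chlorosuccinimide (1.2 equiv), (2R,5R)-2,5-diphenylpyrrolidine (10 mol %), CH2Cl2, 0 °C → rt; pentane, filtration; used at once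
Reagents that add atoms: N-chlorosuccinimide, O=C1CCC(=O)N1Cl
Why: Enamine-catalysed enantioselective α-chlorination of an aldehyde, in which the C2-symmetric pyrrolidine shields one enamine face so that chlorine is delivered to the other and C1 is set as S under catalyst control; the product is used at once because α-chloro aldehydes racemise on standing.

Step 7
Reactants: 8 (4-methoxyphenyl)methanol; 9 tributyl(iodomethyl)stannane
Product: 10 tributyl{[(4-methoxybenzyl)oxy]methyl}stannane
Conditions: NaH, THF/DMF, 0 °C → rt
Reagents that add atoms: none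
Why: Williamson ether synthesis, the sodium alkoxide displacing iodide from the primary tin-bearing carbon; no stereocentre is involved.

Step 8
Reactants: 7 α-chloro aldehyde; 10 alkoxymethylstannane
Product: 13 chlorohydrin pivalate (C1 S; 4Z; both C10 epimers), via alkoxymethyllithium 11 (not isolated), via lithium alkoxide 12 (not isolated)
Conditions: 10, n-BuLi, THF, −78 °C; then 7, −78 °C; then t-BuCOCl, −78 → 0 °C
Reagents that add atoms: pivaloyl chloride, CC(C)(C)C(=O)Cl
Why: Tin–lithium exchange gives the α-alkoxymethyllithium 11, which adds to the highly electrophilic α-chloro aldehyde at −78 °C faster than it deprotonates it (organolithium 1,2-addition, anti chlorohydrin favoured by the Cornforth model), and the lithium alkoxide 12 is O-acylated in the flask before it can close to an epoxide; the new C10 carbinol centre need not be controlled because it is oxidised in step 21, and C1 is not touched.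

Step 9
Reactants: 13 chlorohydrin pivalate
Product: 14 primary allylic alcohol (C6–OH)
Conditions: Bu4NF, THF, 0 °C
Reagents that add atoms: none
Why: Fluoride-mediated desilylation of the primary silyl ether; the pivalate is stable to fluoride and, with no free hydroxyl next to the chloride, no epoxide can form.

Step 10
Reactants: 14 allylic alcohol
Product: 15 Z-enal (C6 aldehyde)
Conditions: Dess–Martin periodinane, NaHCO3, CH2Cl2, 0 °C
Reagents that add atoms: none
Why: Dess–Martin oxidation of the primary allylic alcohol under buffered, non-basic conditions should give the Z-enal without Z to E isomerisation and without touching the chloride, the ester or the benzyl ether.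

Step 11
Reactants: 16 2-methylidenepropane-1,3-diol
Product: 17 2-({[tert-butyl(dimethyl)silyl]oxy}methyl)prop-2-en-1-ol
Conditions: NaH (1.0 equiv), THF, 0 °C; then t-BuMe2SiCl
Reagents that add atoms: tert-butyl(chloro)dimethylsilane, CC(C)(C)[Si](C)(C)Cl
Why: Monosilylation of a symmetrical diol through its monosodium alkoxide, a standard desymmetrising protection; no stereocentre.

Step 12
Reactants: 17 monosilyl ether
Product: 18 {[2-(bromomethyl)prop-2-en-1-yl]oxy}(tert-butyl)dimethylsilane
Conditions: CBr4, PPh3, CH2Cl2, 0 °C
Reagents that add atoms: tetrabromomethane, BrC(Br)(Br)Br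
Why: Appel bromination of the primary allylic alcohol under neutral conditions; direct and allylically transposed substitution give the same bromide, and the silyl ether is stable.

Step 13
Reactants: 18 allylic bromide
Product: 20 3-({[tert-butyl(dimethyl)silyl]oxy}methyl)but-3-enoic acid, via allylmagnesium bromide 19 (not isolated)
Conditions: Mg, THF, 0 °C (slow addition); CO2, −78 °C → rt; aq. NH4Cl
Reagents that add atoms: carbon dioxide, O=C=O
Why: Formation of the allylic Grignard reagent 19 and its carboxylation give the β,γ-unsaturated acid; both termini of the allylmagnesium unit lead to the same acid, and the mild work-up avoids migration of the double bond into conjugation.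

Step 14
Reactants: 20 butenoic acid; 21 (4S)-4-benzyl-1,3-oxazolidin-2-one
Product: 23 (4S)-4-benzyl-3-[3-({[tert-butyl(dimethyl)silyl]oxy}methyl)but-3-enoyl]-1,3-oxazolidin-2-one, via mixed pivalic anhydride 22 (not isolated)
Conditions: t-BuCOCl, Et3N, THF, −20 °C; then 21, LiCl, −20 °C → rt
Reagents that add atoms: none
Why: N-Acylation of the oxazolidinone through the mixed pivalic anhydride 22 with LiCl activation (attack at the less hindered anhydride carbonyl) avoids strong base, which would move the β,γ-double bond into conjugation.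

Step 15
Reactants: 15 Z-enal; 23 N-acyloxazolidinone
Product: 25 syn-aldol adduct (C6 R; C7 S; C1 S; 4Z), via dibutylboron Z-enolate 24 (not isolated)
Conditions: 23, Bu2BOTf, Et3N, CH2Cl2, −78 → 0 °C; then 15, −78 → −10 °C; pH 7 buffer, MeOH, H2O2, 0 °C
Reagents that add atoms: none
Why: Evans syn aldol reaction, in which soft enolisation gives the Z-configured boron dienolate 24 that reacts at its α-carbon (C7) with the enal through a Zimmerman–Traxler chair while the benzyl group of the (S)-auxiliary shields one enolate face, so that C6 and C7 are created syn in the absolute sense of the target; the boron enolate adds only to the aldehyde and leaves the pivalate and the chloride alone.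

Step 16
Reactants: 25 syn-aldol adduct
Product: 26 Weinreb amide (C8)
Conditions: MeNHOMe·HCl, AlMe3, THF, −20 → 0 °C
Reagents that add atoms: N,O-dimethylhydroxylamine hydrochloride, CNOC.Cl
Why: Aluminium-amide transamidation of the N-acyloxazolidinone to the Weinreb amide, assisted by chelation of the free C6 hydroxyl, releases the auxiliary under conditions that do not epimerise C7 and are too mild to aminolyse the hindered pivalate.

Step 17
Reactants: 26 Weinreb amide
Product: 27 C6 tert-butyldimethylsilyl ether of 26
Conditions: t-BuMe2SiOTf, 2,6-lutidine, CH2Cl2, −78 → 0 °C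
Reagents that add atoms: tert-butyldimethylsilyl trifluoromethanesulfonate, CC(C)(C)[Si](C)(C)OS(=O)(=O)C(F)(F)F
Why: Silylation of the hindered secondary allylic alcohol with a silyl triflate and a non-nucleophilic base masks C6–OH, which would otherwise quench the enolate of the key step and open a retro-aldol path across C6–C7.

Step 18
Reactants: 27 silylated Weinreb amide
Product: 28 C8 methyl ketone
Conditions: MeMgBr, THF, −20 → 0 °C
Reagents that add atoms: methylmagnesium bromide, C[Mg]Br
Why: Weinreb ketone synthesis, in which the Grignard reagent adds once to give a stable magnesium chelate that collapses to the methyl ketone (C8, with C9 as its methyl group) only on work-up, so C7 is never exposed to base as a ketone and the hindered pivalate and the secondary chloride do not react.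

Step 19
Reactants: 28 methyl ketone
Product: 30 triethylsilyl enol ether (C8–O–Si; C8=C9), via lithium enolate 29 (not isolated)
Conditions: LiN(i-Pr)2, Et3SiCl, THF, −78 °C (in situ quench); Et3N, pentane, cold aq. NaHCO3
Reagents that add atoms: chlorotriethylsilane, CC[Si](Cl)(CC)CC
Why: Kinetic enolisation with in situ O-silylation, in which the hindered amide base removes a proton from the unhindered methyl group (C9) rather than from the more acidic but shielded C7 methine and the lithium enolate 29 is trapped at once, fixes the regiochemistry of the enolate needed in step 22; the triethylsilyl group is chosen because it survives steps 20 and 21.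

Step 20
Reactants: 30 silyl enol ether pivalate
Product: 31 chlorohydrin (free C10–OH)
Conditions: i-Bu2AlH, CH2Cl2, −78 °C; aq. KNaC4H4O6
Reagents that add atoms: none
Why: Reductive cleavage of the pivalate with an aluminium hydride at −78 °C frees the C10 hydroxyl without acid, base or fluoride, none of which the silyl enol ether would tolerate; the secondary chloride and the silyl ethers are inert.

Step 21
Reactants: 31 chlorohydrin
Product: 32 α-chloro ketone silyl enol ether (C1 S; C6 R; C7 S; 4Z)
Conditions: Dess–Martin periodinane, NaHCO3, CH2Cl2, 0 °C; filtration through Et3N-deactivated silica; used directly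
Reagents that add atoms: none
Why: Dess–Martin oxidation of the chlorohydrin under bicarbonate buffering should give the α-chloro ketone without enolisation (hence no epimerisation at C1) and without hydrolysing or oxidising the silyl enol ether.

Step 22
Reactants: 32 α-chloro ketone silyl enol ether
Product: 35 ten-membered epoxy ketone (1R;6R;7S;10S;4Z), via tetrabutylammonium enolate 33 (not isolated), via macrocyclic chloro alkoxide 34 (not isolated)
Conditions: Bu4N[Ph3SiF2] (1.2 equiv), 4 Å sieves, THF, slow addition of 32 to 0.001 M, −40 → 0 °C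
Reagents that add atoms: none
Why: Proposed new method: fluoride from the silicate attacks the triethylsilyl group and releases the C8 methyl-ketone enolate regiospecifically as its ammonium salt 33, whose C9 adds to the C10 ketone (activated by the α-chloride and the α-alkoxy group) to give the ten-membered aldolate 34, and the tertiary alkoxide then displaces the vicinal chloride from the rear; the closest known reaction types are fluoride-promoted aldol additions of silyl enol ethers and Darzens-type additions of enolates to α-chloro ketones that end in epoxide closure, neither documented as a ten-membered ring closure. The carbocycle closes by a 10-(enolexo)-exo-trig aldol addition and the oxirane by 3-exo-tet substitution. The new C10 centre is controlled by the C1 chloride: in the reactive conformer the C10=O and C1–Cl dipoles are opposed (Cornforth model; the polar Felkin–Anh model predicts the same) and C9 enters past the C1 hydrogen, so that after closure C9 is trans to C2 and C14 is cis to C2. C1 ends as R because the S chloride set in step 6 is inverted once. The step needs C-attack at C10 to outrun proton transfer from C1–H or C14–H to the enolate and intermolecular aldol addition; the non-basic anhydrous fluoride source, low temperature and high dilution serve this, and because the aldol addition is reversible while chloride loss is not, mis-added forms return to the enolate and are drained through the aldolate that can reach the anti-periplanar O–C–C–Cl geometry. C6, C7 and the Z-alkene stay untouched provided the enolate does not equilibrate toward C7, which the absence of excess base and the short enolate lifetime are meant to ensure.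

Step 23
Reactants: 35 epoxy ketone
Product: 36 C8 alcohol (8R)
Conditions: NaBH4, CeCl3·7H2O, MeOH/THF, −78 → −40 °C
Reagents that add atoms: none
Why: Luche-type 1,2-reduction of the ring ketone, in which hydride should attack from the periphery of the ten-membered ring, anti to the C6–C7 ring bond and past the small C7 hydrogen rather than the branched C11 substituent (Felkin–Anh sense), places the new C8 oxygen cis to the C11 side chain (8R); the cerium salt speeds carbonyl addition and suppresses enolisation toward C7 and opening of the β,γ-epoxide.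

Step 24
Reactants: 36 C8 alcohol
Product: 37 C8 isobutyrate
Conditions: (i-PrCO)2O, 4-(dimethylamino)pyridine, Et3N, CH2Cl2, rt
Reagents that add atoms: isobutyric anhydride, CC(C)C(=O)OC(=O)C(C)C
Why: Acylation of the secondary alcohol with the anhydride under nucleophilic catalysis by 4-(dimethylamino)pyridine installs the isobutyrate while every other oxygen is still protected, which fixes the ester at C8.

Step 25
Reactants: 37 C8 isobutyrate
Product: 38 C6,C12-diol
Conditions: Bu4NF, AcOH (1:1), THF, 0 °C → rt
Reagents that add atoms: none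
Why: Fluoride-mediated cleavage of both silyl ethers, buffered with acetic acid so that the freed C6 and C12 hydroxyls do not take over the C8 acyl group by base-induced migration and the epoxide is not opened.

Step 26
Reactants: 38 diol
Product: 41 α-methylene lactone 4-methoxybenzyl ether, via hydroxy enal 39 (not isolated), via lactol 40 (not isolated)
Conditions: 2,2,6,6-tetramethylpiperidin-1-oxyl (0.2 equiv), PhI(OAc)2 (3 equiv), CH2Cl2, rt
Reagents that add atoms: none
Why: Oxoammonium-catalysed oxidative lactonisation, in which the primary allylic C12 alcohol is oxidised much faster than the secondary C6 alcohol, the hydroxy enal 39 closes with the C6 hydroxyl to the five-membered lactol 40 and this is oxidised to the lactone; C6 and C7 (trans ring fusion) are already fixed and the C8 oxygen is blocked as the ester, so only the 6,12-lactone can form.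

Step 27
Reactants: 41 lactone 4-methoxybenzyl ether
Product: 42 target (CNP0247143.1)
Conditions: DDQ, CH2Cl2/pH 7 phosphate buffer, 0 °C
Reagents that add atoms: none
Why: Oxidative cleavage of the 4-methoxybenzyl ether with DDQ in wet buffered solvent (benzylic hydride abstraction, then hydrolysis of the oxocarbenium ion) frees C14–OH under neutral conditions that the epoxide, the esters and the α-methylene lactone tolerate.

**Compound list**

1 | nerol, (2Z)-3,7-dimethylocta-2,6-dien-1-ol | CC(C)=CCC/C(C)=C\CO | starting material
2 | tert-butyl{[(2Z)-3,7-dimethylocta-2,6-dien-1-yl]oxy}diphenylsilane | CC(C)=CCC/C(C)=C\CO[Si](c1ccccc1)(c1ccccc1)C(C)(C)C | intermediate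
3 | tert-butyl{[(2Z)-5-(3,3-dimethyloxiran-2-yl)-3-methylpent-2-en-1-yl]oxy}diphenylsilane (racemic) | CC1(C)OC1CC/C(C)=C\CO[Si](c1ccccc1)(c1ccccc1)C(C)(C)C | intermediate
4 | (4Z)-6-[(tert-butyldiphenylsilyl)oxy]-4-methylhex-4-enal | O=CCC/C(C)=C\CO[Si](c1ccccc1)(c1ccccc1)C(C)(C)C | intermediate
5 | tert-butyl{[(2Z)-7-methoxy-3-methylhepta-2,6-dien-1-yl]oxy}diphenylsilane (E/Z at the enol ether) | COC=CCC/C(C)=C\CO[Si](c1ccccc1)(c1ccccc1)C(C)(C)C | intermediate
6 | (5Z)-7-[(tert-butyldiphenylsilyl)oxy]-5-methylhept-5-enal | O=CCCC/C(C)=C\CO[Si](c1ccccc1)(c1ccccc1)C(C)(C)C | intermediate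
7 | (2S,5Z)-7-[(tert-butyldiphenylsilyl)oxy]-2-chloro-5-methylhept-5-enal | O=C[C@@H](Cl)CC/C(C)=C\CO[Si](c1ccccc1)(c1ccccc1)C(C)(C)C | intermediate
8 | (4-methoxyphenyl)methanol | COc1ccc(CO)cc1 | starting material
9 | tributyl(iodomethyl)stannane | CCCC[Sn](CCCC)(CCCC)CI | starting material
10 | tributyl{[(4-methoxybenzyl)oxy]methyl}stannane | CCCC[Sn](CCCC)(CCCC)COCc1ccc(OC)cc1 | intermediate
11 | {[(4-methoxybenzyl)oxy]methyl}lithium | [Li]COCc1ccc(OC)cc1 | intermediate (not isolated)
12 | lithium (3S,6Z)-8-[(tert-butyldiphenylsilyl)oxy]-3-chloro-1-[(4-methoxybenzyl)oxy]-6-methyloct-6-en-2-olate (both C2 epimers) | [Li+].[O-]C(COCc1ccc(OC)cc1)[C@@H](Cl)CC/C(C)=C\CO[Si](c1ccccc1)(c1ccccc1)C(C)(C)C | intermediate (not isolated)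
13 | (3S,6Z)-8-[(tert-butyldiphenylsilyl)oxy]-3-chloro-1-[(4-methoxybenzyl)oxy]-6-methyloct-6-en-2-yl 2,2-dimethylpropanoate (both C2 epimers; C2 is C10 of the target) | CC(C)(C)C(=O)OC(COCc1ccc(OC)cc1)[C@@H](Cl)CC/C(C)=C\CO[Si](c1ccccc1)(c1ccccc1)C(C)(C)C | intermediate
14 | (3S,6Z)-3-chloro-8-hydroxy-1-[(4-methoxybenzyl)oxy]-6-methyloct-6-en-2-yl 2,2-dimethylpropanoate | CC(C)(C)C(=O)OC(COCc1ccc(OC)cc1)[C@@H](Cl)CC/C(C)=C\CO | intermediate
15 | (3S,6Z)-3-chloro-1-[(4-methoxybenzyl)oxy]-6-methyl-8-oxooct-6-en-2-yl 2,2-dimethylpropanoate | CC(C)(C)C(=O)OC(COCc1ccc(OC)cc1)[C@@H](Cl)CC/C(C)=C\C=O | intermediate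
16 | 2-methylidenepropane-1,3-diol | C=C(CO)CO | starting material
17 | 2-({[tert-butyl(dimethyl)silyl]oxy}methyl)prop-2-en-1-ol | C=C(CO)CO[Si](C)(C)C(C)(C)C | intermediate
18 | {[2-(bromomethyl)prop-2-en-1-yl]oxy}(tert-butyl)dimethylsilane | C=C(CBr)CO[Si](C)(C)C(C)(C)C | intermediate
19 | [2-({[tert-butyl(dimethyl)silyl]oxy}methyl)prop-2-en-1-yl]magnesium bromide | C=C(C[Mg]Br)CO[Si](C)(C)C(C)(C)C | intermediate (not isolated)
20 | 3-({[tert-butyl(dimethyl)silyl]oxy}methyl)but-3-enoic acid | C=C(CC(=O)O)CO[Si](C)(C)C(C)(C)C | intermediate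
21 | (4S)-4-benzyl-1,3-oxazolidin-2-one | O=C1N[C@@H](Cc2ccccc2)CO1 | starting material
22 | 3-({[tert-butyl(dimethyl)silyl]oxy}methyl)but-3-enoic 2,2-dimethylpropanoic anhydride | C=C(CC(=O)OC(=O)C(C)(C)C)CO[Si](C)(C)C(C)(C)C | intermediate (not isolated)
23 | (4S)-4-benzyl-3-[3-({[tert-butyl(dimethyl)silyl]oxy}methyl)but-3-enoyl]-1,3-oxazolidin-2-one | C=C(CO[Si](C)(C)C(C)(C)C)CC(=O)N1[C@@H](Cc2ccccc2)COC1=O | intermediate
24 | dibutylboron Z-enolate of 23 | C=C(CO[Si](C)(C)C(C)(C)C)/C=C(\OB(CCCC)CCCC)N1[C@@H](Cc2ccccc2)COC1=O | intermediate (not isolated)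
25 | (4S)-4-benzyl-3-[(2S,3R,4Z,8S)-8-chloro-3-hydroxy-10-[(4-methoxybenzyl)oxy]-5-methyl-9-(pivaloyloxy)-2-(3-{[tert-butyl(dimethyl)silyl]oxy}prop-1-en-2-yl)dec-4-enoyl]-1,3-oxazolidin-2-one (acyl C1–C10 are target C8, C7, C6, C5, C4, C3, C2, C1, C10, C14; C9 epimers) | C=C(CO[Si](C)(C)C(C)(C)C)[C@H](C(=O)N1[C@@H](Cc2ccccc2)COC1=O)[C@H](O)/C=C(/C)CC[C@H](Cl)C(OC(=O)C(C)(C)C)COCc1ccc(OC)cc1 | intermediate
26 | Weinreb amide: (2S,3R,4Z,8S)-8-chloro-3-hydroxy-N-methoxy-10-[(4-methoxybenzyl)oxy]-N,5-dimethyl-9-(pivaloyloxy)-2-(3-{[tert-butyl(dimethyl)silyl]oxy}prop-1-en-2-yl)dec-4-enamide | C=C(CO[Si](C)(C)C(C)(C)C)[C@H](C(=O)N(C)OC)[C@H](O)/C=C(/C)CC[C@H](Cl)C(OC(=O)C(C)(C)C)COCc1ccc(OC)cc1 | intermediate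
27 | 3-O-tert-butyldimethylsilyl ether of 26 (C6–OSi in target numbering) | C=C(CO[Si](C)(C)C(C)(C)C)[C@H](C(=O)N(C)OC)[C@H](O[Si](C)(C)C(C)(C)C)/C=C(/C)CC[C@H](Cl)C(OC(=O)C(C)(C)C)COCc1ccc(OC)cc1 | intermediate
28 | methyl ketone: (3S,4R,5Z,9S)-4-{[tert-butyl(dimethyl)silyl]oxy}-3-(3-{[tert-butyl(dimethyl)silyl]oxy}prop-1-en-2-yl)-9-chloro-11-[(4-methoxybenzyl)oxy]-6-methyl-2-oxoundec-5-en-10-yl 2,2-dimethylpropanoate | C=C(CO[Si](C)(C)C(C)(C)C)[C@H](C(C)=O)[C@H](O[Si](C)(C)C(C)(C)C)/C=C(/C)CC[C@H](Cl)C(OC(=O)C(C)(C)C)COCc1ccc(OC)cc1 | intermediate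
29 | lithium enolate of 28 (deprotonated at the methyl group C9) | [Li+].C=C(CO[Si](C)(C)C(C)(C)C)[C@H](C(=C)[O-])[C@H](O[Si](C)(C)C(C)(C)C)/C=C(/C)CC[C@H](Cl)C(OC(=O)C(C)(C)C)COCc1ccc(OC)cc1 | intermediate (not isolated)
30 | triethylsilyl enol ether of 28 (C8–OSiEt3, C8=C9H2; C1 S, C6 R, C7 S, 4Z) | C=C(CO[Si](C)(C)C(C)(C)C)[C@H](C(=C)O[Si](CC)(CC)CC)[C@H](O[Si](C)(C)C(C)(C)C)/C=C(/C)CC[C@H](Cl)C(OC(=O)C(C)(C)C)COCc1ccc(OC)cc1 | intermediate
31 | chlorohydrin: 30 with free C10–OH in place of the pivalate | C=C(CO[Si](C)(C)C(C)(C)C)[C@H](C(=C)O[Si](CC)(CC)CC)[C@H](O[Si](C)(C)C(C)(C)C)/C=C(/C)CC[C@H](Cl)C(O)COCc1ccc(OC)cc1 | intermediate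
32 | open-chain key-step precursor: C8 triethylsilyl enol ether with C1 (S) chloride and C10 ketone, C6 (R) and C12 tert-butyldimethylsilyl ethers, C14 4-methoxybenzyl ether, C7 S, 4Z | C=C(CO[Si](C)(C)C(C)(C)C)[C@H](C(=C)O[Si](CC)(CC)CC)[C@H](O[Si](C)(C)C(C)(C)C)/C=C(/C)CC[C@H](Cl)C(=O)COCc1ccc(OC)cc1 | intermediate
33 | tetrabutylammonium C8 enolate of the chloro ketone | C=C(CO[Si](C)(C)C(C)(C)C)[C@H](C(=C)[O-])[C@H](O[Si](C)(C)C(C)(C)C)/C=C(/C)CC[C@H](Cl)C(=O)COCc1ccc(OC)cc1.CCCC[N+](CCCC)(CCCC)CCCC | intermediate (not isolated)
34 | ten-membered aldolate: C8 ketone, C10 alkoxide (10S), C1 chloride (1S), tetrabutylammonium salt | CC(C)(C)[Si](C)(C)O[C@@H]1/C=C(/C)CC[C@H](Cl)[C@@]([O-])(COCc2ccc(OC)cc2)CC(=O)[C@H]1C(=C)CO[Si](C)(C)C(C)(C)C.CCCC[N+](CCCC)(CCCC)CCCC | intermediate (not isolated)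
35 | key-step product: (4Z)-1,10-epoxygermacra-4,11(13)-dien-8-one with 6-O- and 12-O-tert-butyldimethylsilyl and 14-O-(4-methoxybenzyl) groups; (1R,6R,7S,10S) | CC(C)(C)[Si](C)(C)O[C@@H]1/C=C(/C)CC[C@H]2O[C@]2(COCc3ccc(OC)cc3)CC(=O)[C@H]1C(=C)CO[Si](C)(C)C(C)(C)C | intermediate
36 | 8-alcohol of 35; (1R,6R,7R,8R,10S) | CC(C)(C)[Si](C)(C)O[C@@H]1/C=C(/C)CC[C@H]2O[C@]2(COCc3ccc(OC)cc3)C[C@@H](O)[C@H]1C(=C)CO[Si](C)(C)C(C)(C)C | intermediate
37 | 8-O-(2-methylpropanoyl) ester of 36; (1R,6R,7R,8R,10S) | CC(C)(C)[Si](C)(C)O[C@@H]1/C=C(/C)CC[C@H]2O[C@]2(COCc3ccc(OC)cc3)C[C@@H](OC(=O)C(C)C)[C@H]1C(=C)CO[Si](C)(C)C(C)(C)C | intermediate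
38 | 6,12-diol: 37 without the two silyl groups; configuration at C1, C6, C7, C8, C10 as in 42 | O[C@@H]1/C=C(/C)CC[C@H]2O[C@]2(COCc3ccc(OC)cc3)C[C@@H](OC(=O)C(C)C)[C@H]1C(=C)CO | intermediate
39 | hydroxy enal: 38 with C12 as the aldehyde | O[C@@H]1/C=C(/C)CC[C@H]2O[C@]2(COCc3ccc(OC)cc3)C[C@@H](OC(=O)C(C)C)[C@H]1C(=C)C=O | intermediate (not isolated)
40 | 6,12-lactol (C12 epimers) | C=C1C(O)O[C@@H]2/C=C(/C)CC[C@H]3O[C@]3(COCc4ccc(OC)cc4)C[C@@H](OC(=O)C(C)C)[C@@H]12 | intermediate (not isolated)
41 | 14-O-(4-methoxybenzyl) ether of the target; (1R,6R,7R,8R,10S,4Z) | C=C1C(=O)O[C@@H]2/C=C(/C)CC[C@H]3O[C@]3(COCc4ccc(OC)cc4)C[C@@H](OC(=O)C(C)C)[C@@H]12 | intermediate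
42 | CNP0247143.1: (1R,6R,7R,8R,10S,4Z)-1,10-epoxy-14-hydroxy-8-(2-methylpropanoyloxy)germacra-4,11(13)-dien-12,6-olide | C=C1C(=O)O[C@@H]2/C=C(/C)CC[C@H]3O[C@]3(CO)C[C@@H](OC(=O)C(C)C)[C@@H]12 | target

**Counts and risks**

Total step count: 27. Longest linear sequence: 22 steps (steps 1–6, 8–10 and 15–27, from nerol). Step 7 (one step) and steps 11–14 (four steps) are side branches.

Steps most likely to fail:

1. Step 22 (key step). What may go wrong: proton transfer from the acidic C1–H or C14–H positions of the chloro ketone to the free enolate (then epimerisation at C1 or Favorskii-type loss of chloride), intermolecular aldol addition, or ring closure slow enough for the enolate to equilibrate toward C7. Fallback with known reaction types, leaving the route at 32 and returning at 35: the silyl enol ether 32 is brominated at C9 with N-bromosuccinimide (THF, −78 °C), a regiospecific α-bromination of a silyl enol ether, to give the bromomethyl ketone F1. F1 is added slowly to Zn dust and Et2AlCl in THF at −20 °C; zinc inserts into the C–Br bond in preference to the C–Cl bond, and the aluminium enolate, which is too weakly basic to deprotonate the chloro ketone, adds to the C10 carbonyl through a closed, chelated transition state. This is an intramolecular Reformatsky-type aldol cyclisation, a ring closure known for medium and large carbocycles, and should give the ten-membered chlorohydrin F2 with the same Cornforth preference at C10. K2CO3 in methanol at 0 °C then closes the oxirane with inversion at C1 and gives 35.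

2. Step 19. What may go wrong: abstraction of the C7 proton (allylic and α to the carbonyl) competing with deprotonation of the methyl group, which would scramble C7, expel the C6 silyloxy group by β-elimination or give the wrong enol ether regioisomer. Fallback leaving the route at 27 and returning at 30: the Weinreb amide 27 is treated with bromomethyllithium made in the flask (CH2Br2, MeLi·LiBr, THF, −78 °C) to give the bromomethyl ketone F3 without any enolisation step. Zinc dust and Et3SiCl (MeCN/Et2O, 0 °C) then turn the C–Br bond into the zinc enolate, which is silylated on oxygen (Reformatsky-type generation of a regiodefined enolate), and give the same triethylsilyl enol ether 30; the temperature is kept at 0 °C so that the β-acyloxy chloride does not undergo reductive elimination.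

3. Step 23. What may go wrong: hydride delivery to the other face of the C8 carbonyl if the ring prefers a conformer that exposes it (poor or reversed facial selectivity). Fallback leaving the route at 35 and returning at 37: the reduction is then run for that face (LiBH(s-Bu)3, THF, −78 °C) to give the C8 epimer F4, which is esterified with inversion by a Mitsunobu reaction with isobutyric acid (PPh3, diisopropyl azodicarboxylate, toluene, 0 °C → rt); displacement of the activated oxygen by isobutyrate gives 37 directly.

**Further compounds**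

F1 | step 22 | bromomethyl ketone: C9 bromide of the C8 ketone with the C1 chloride and C10 ketone of 32 unchanged | C=C(CO[Si](C)(C)C(C)(C)C)[C@H](C(=O)CBr)[C@H](O[Si](C)(C)C(C)(C)C)/C=C(/C)CC[C@H](Cl)C(=O)COCc1ccc(OC)cc1
F2 | step 22 | ten-membered chlorohydrin: C8 ketone, C10 tertiary alcohol (10S), C1 chloride (1S), other groups as in 35 | CC(C)(C)[Si](C)(C)O[C@@H]1/C=C(/C)CC[C@H](Cl)[C@@](O)(COCc2ccc(OC)cc2)CC(=O)[C@H]1C(=C)CO[Si](C)(C)C(C)(C)C
F3 | step 19 | bromomethyl ketone corresponding to 28 (C9 bromide; C10 pivalate retained) | C=C(CO[Si](C)(C)C(C)(C)C)[C@H](C(=O)CBr)[C@H](O[Si](C)(C)C(C)(C)C)/C=C(/C)CC[C@H](Cl)C(OC(=O)C(C)(C)C)COCc1ccc(OC)cc1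
F4 | step 23 | C8 epimer of 36 (8S alcohol) | CC(C)(C)[Si](C)(C)O[C@@H]1/C=C(/C)CC[C@H]2O[C@]2(COCc3ccc(OC)cc3)C[C@H](O)[C@H]1C(=C)CO[Si](C)(C)C(C)(C)C
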